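**Plan**
- Retrosynthesis: the C7–C8 bond (benzylic carbinol carbon to the aryloxy-bearing carbon) is cut first, then the C9–auxiliary bond, the indol-5-yl O–CH2 ether bond, the amide C–N bond and the diaryl ether C–O bond.
- Enabling feature: C8 carries the indol-5-yl ether oxygen and the C9 hydroxymethyl, so C8–C9 is an aryloxyacetyl unit whose CH2 becomes enolisable once C9 is an N-acyl oxazolidinone. C7 is a benzylic carbinol on ring A (the trioxygenated benzene) and maps onto the ring A aldehyde.
- Forward: ring A iodide and methyl p-coumarate are joined (diaryl ether), the ester is hydrolysed, serotonin is acylated, and the 5-hydroxyl is alkylated with a bromoacetyl imide. An intramolecular anti-aldol then closes the 21-membered ring; reductive removal of the auxiliary and deallylation finish the route.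
- Stereochemistry: C7 and C8 are both set in the ring closure by (S)-4-benzyloxazolidin-2-one through a magnesium-chelated Z-enolate (anti, erythro). The E-alkene comes from methyl p-coumarate.

Key step: step 7

Remark: the side chain is numbered C7 (benzylic carbinol), C8 (aryloxy carbon), C9 (CH2OH); the target is (7R,8S), the anti (erythro) isomer, and the facial sense of the magnesium aldol is taken from the chelated Z-enolate model.

**Step 1**
Reactants: 1 5-iodovanillin (4-hydroxy-3-iodo-5-methoxybenzaldehyde)
Product: 2 4-(allyloxy)-3-iodo-5-methoxybenzaldehyde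
Conditions: allyl bromide, K2CO3, DMF, rt
Reagents that add atoms: allyl bromide, C=CCBr
Why: Williamson etherification of the acidic para-formyl phenol installs an allyl group that should survive base, Lewis acid and hydride and leave under neutral zerovalent-palladium conditions at the end.

**Step 2**
Reactants: 2 4-(allyloxy)-3-iodo-5-methoxybenzaldehyde; 3 methyl (E)-4-hydroxycinnamate (methyl p-coumarate)
Product: 4 methyl (E)-3-{4-[2-(allyloxy)-5-formyl-3-methoxyphenoxy]phenyl}acrylate
Conditions: CuI (10 mol%), N,N-dimethylglycine·HCl (30 mol%), Cs2CO3, 1,4-dioxane, 90 °C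
Reagents that add atoms: none
Why: Ullmann-type copper-catalysed C–O coupling of the aryl iodide (activated by the formyl group, the ortho alkoxy group being tolerated with the amino acid ligand) with the phenoxide of 3 should form the diaryl ether and carry the E-alkene through unchanged.

**Step 3**
Reactants: 4 methyl (E)-3-{4-[2-(allyloxy)-5-formyl-3-methoxyphenoxy]phenyl}acrylate
Product: 5 (E)-3-{4-[2-(allyloxy)-5-formyl-3-methoxyphenoxy]phenyl}acrylic acid
Conditions: LiOH·H2O, THF/MeOH/H2O, rt; then 1 M HCl
Reagents that add atoms: lithium hydroxide, [Li+].[OH-]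
Why: Saponification of the methyl ester should be clean because the aldehyde has no alpha hydrogen and the aryl allyl ether is inert to hydroxide.

**Step 4**
Reactants: 5 (E)-3-{4-[2-(allyloxy)-5-formyl-3-methoxyphenoxy]phenyl}acrylic acid; 6 serotonin hydrochloride (5-hydroxytryptamine hydrochloride)
Product: 7 (E)-3-{4-[2-(allyloxy)-5-formyl-3-methoxyphenoxy]phenyl}-N-[2-(5-hydroxy-1H-indol-3-yl)ethyl]acrylamide
Conditions: EDC·HCl, HOBt, iPr2NEt, DMF, 0 °C to rt (acid pre-activated, then 6); dilute aqueous acid work-up
Reagents that add atoms: none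
Why: Carbodiimide amide coupling through the HOBt ester should acylate the primary amine in preference to the phenol and the indole nitrogen, and any imine formed reversibly at the aldehyde is hydrolysed in the acidic work-up.

**Step 5**
Reactants: 8 (S)-4-benzyloxazolidin-2-one
Product: 9 (S)-4-benzyl-3-(bromoacetyl)oxazolidin-2-one
Conditions: n-BuLi, THF, −78 °C; then BrCH2COBr, −78 to 0 °C
Reagents that add atoms: bromoacetyl bromide, BrCC(Br)=O
Why: N-acylation of the lithiated oxazolidinone should occur at the acid bromide, which is far more reactive than the alkyl bromide.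

**Step 6**
Reactants: 7 (E)-3-{4-[2-(allyloxy)-5-formyl-3-methoxyphenoxy]phenyl}-N-[2-(5-hydroxy-1H-indol-3-yl)ethyl]acrylamide; 9 (S)-4-benzyl-3-(bromoacetyl)oxazolidin-2-one
Product: 10 seco aldehyde imide, (E)-3-{4-[2-(allyloxy)-5-formyl-3-methoxyphenoxy]phenyl}-N-[2-(5-{2-[(S)-4-benzyl-2-oxooxazolidin-3-yl]-2-oxoethoxy}-1H-indol-3-yl)ethyl]acrylamide
Conditions: K2CO3, MeCN, rt
Reagents that add atoms: none
Why: Williamson etherification (SN2 at the alpha-bromo imide carbon) by the only phenoxide present should be fast, and carbonate is too weak to deprotonate the indole or amide N–H.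

**Step 7**
Reactants: 10 seco aldehyde imide
Product: 12 21-membered macrocyclic anti-aldol imide with free C7 hydroxyl (C7 R; C8 R by the imide priorities; ring A O-allyl; C9 still the N-acyl oxazolidinone), via C7 O-trimethylsilyl ether of the aldol 11 (not isolated)
Conditions: MgCl2 (2 equiv), Et3N, TMSCl, EtOAc/THF, rt, 10 added by syringe pump (final ca. 2 mM); then 1 M HCl, THF, 0 °C
Reagents that add atoms: chlorotrimethylsilane, C[Si](C)(C)Cl (its Me3Si group is carried by 11 only and is lost in the acid work-up)
Why: Proposed new method: MgCl2/Et3N soft enolisation of the aryloxyacetyl imide (two-point binding of the imide carbonyls, CH2 acidified by the indol-5-yloxy group) should give the magnesium-chelated Z-enolate, which adds to the tethered ring A aldehyde; O-silylation of the magnesium aldolate by TMSCl makes the addition irreversible and frees the metal, giving 11, which the acid work-up desilylates to 12. The closest known reaction type is the intermolecular magnesium-halide-catalysed direct anti-aldol reaction of N-acyloxazolidinones with non-enolisable aromatic aldehydes, proposed here as a macrocyclisation on an aryloxyacetyl imide; because the reagents tolerate the aldehyde, the substrate can be added slowly to an excess of them, which a preformed boron or lithium enolate would not allow. The 21-membered ring closes in a 21-(enolexo)-exo-trig mode by forming the C7–C8 bond. C8 is controlled by the (S)-benzyl group of the auxiliary, which shields one face of the chelated Z-enolate so that the aldehyde adds to the face an alkylating agent would take, and C7 by the boat-like magnesium-bridged transition state that places the new hydroxyl anti to the aryloxy group, giving the (2R,3R)-aldol that corresponds to (7R,8S) after reduction. The step needs ring closure over oligomerisation (pseudo-high dilution; rigid aryl, E-alkene and indole spacers), a single enolisable site (the aldehyde has no alpha hydrogen, the amide and indole N–H are not deprotonated by Et3N, and the secondary cinnamamide is too poor an acceptor to compete) and anti over syn addition (Z-enolate geometry enforced by chelation).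

**Step 8**
Reactants: 12 macrocyclic anti-aldol imide
Product: 13 O-allyl macrocyclic diol, the (7R,8S)-7-hydroxy-8-(hydroxymethyl) macrocycle with ring A phenol still as allyl ether
Conditions: LiBH4, THF, H2O (1 equiv), 0 °C
Reagents that add atoms: none
Why: Reductive cleavage of the N-acyl oxazolidinone by LiBH4 (hydride attack at the exocyclic imide carbonyl, assisted by lithium chelation with the beta-hydroxyl) should give the primary alcohol without touching C7 or C8, the secondary cinnamamide and the aryl allyl ether being inert at 0 °C.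

**Step 9**
Reactants: 13 O-allyl macrocyclic diol
Product: 14 CNP0276372.1 (target)
Conditions: Pd(PPh3)4 (5 mol%), morpholine, degassed THF, rt
Reagents that add atoms: none
Why: Tsuji–Trost-type deallylation, in which zerovalent palladium adds oxidatively to the aryl allyl ether and morpholine captures the pi-allyl complex, should free the phenol under neutral conditions that leave the para-hydroxybenzylic alcohol, the indole and the cinnamamide intact.

**Compound list**
1 | 5-iodovanillin (4-hydroxy-3-iodo-5-methoxybenzaldehyde) | O=Cc1cc(OC)c(O)c(I)c1 | starting material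
2 | 4-(allyloxy)-3-iodo-5-methoxybenzaldehyde | O=Cc1cc(OC)c(OCC=C)c(I)c1 | intermediate
3 | methyl (E)-4-hydroxycinnamate | COC(=O)/C=C/c1ccc(O)cc1 | starting material
4 | methyl (E)-3-{4-[2-(allyloxy)-5-formyl-3-methoxyphenoxy]phenyl}acrylate | O=Cc1cc(OC)c(OCC=C)c(Oc2ccc(/C=C/C(=O)OC)cc2)c1 | intermediate
5 | (E)-3-{4-[2-(allyloxy)-5-formyl-3-methoxyphenoxy]phenyl}acrylic acid | O=Cc1cc(OC)c(OCC=C)c(Oc2ccc(/C=C/C(=O)O)cc2)c1 | intermediate
6 | serotonin hydrochloride | Cl.NCCc1c[nH]c2ccc(O)cc12 | starting material
7 | (E)-3-{4-[2-(allyloxy)-5-formyl-3-methoxyphenoxy]phenyl}-N-[2-(5-hydroxy-1H-indol-3-yl)ethyl]acrylamide | O=Cc1cc(OC)c(OCC=C)c(Oc2ccc(/C=C/C(=O)NCCc3c[nH]c4ccc(O)cc34)cc2)c1 | intermediate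
8 | (S)-4-benzyloxazolidin-2-one | O=C1N[C@@H](Cc2ccccc2)CO1 | starting material
9 | (S)-4-benzyl-3-(bromoacetyl)oxazolidin-2-one | BrCC(=O)N1[C@@H](Cc2ccccc2)COC1=O | intermediate
10 | seco aldehyde imide | O=Cc1cc(OC)c(OCC=C)c(Oc2ccc(/C=C/C(=O)NCCc3c[nH]c4ccc(OCC(=O)N5[C@@H](Cc6ccccc6)COC5=O)cc34)cc2)c1 | intermediate
11 | C7 O-trimethylsilyl ether of the macrocyclic anti-aldol imide (not isolated) | COc1cc2cc(c1OCC=C)Oc1ccc(cc1)/C=C/C(=O)NCCc1c[nH]c3ccc(cc13)O[C@@H](C(=O)N4[C@@H](Cc5ccccc5)COC4=O)[C@@H]2O[Si](C)(C)C | intermediate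
12 | macrocyclic anti-aldol imide | COc1cc2cc(c1OCC=C)Oc1ccc(cc1)/C=C/C(=O)NCCc1c[nH]c3ccc(cc13)O[C@@H](C(=O)N4[C@@H](Cc5ccccc5)COC4=O)[C@@H]2O | intermediate
13 | O-allyl macrocyclic (7R,8S)-diol | COc1cc2cc(c1OCC=C)Oc1ccc(cc1)/C=C/C(=O)NCCc1c[nH]c3ccc(cc13)O[C@@H](CO)[C@@H]2O | intermediate
14 | CNP0276372.1 | COc1cc2cc(c1O)Oc1ccc(cc1)/C=C/C(=O)NCCc1c[nH]c3ccc(cc13)O[C@@H](CO)[C@@H]2O | target

**Step count and risks**
Total steps: 9. Longest linear sequence: 8 (steps 1, 2, 3, 4, 6, 7, 8, 9).

Steps most likely to fail:

1. Step 7 (oligomerisation outrunning ring closure, sluggish enolisation at high dilution, or erosion of the anti selectivity by the tether). The fallback runs the aldol between two molecules, in the established intermolecular form of the same magnesium-halide anti-aldol, and closes the ring at the amide by macrolactamisation. It sets out from 4 (with 6 and 9) and comes back to the route at 14. Compound 6 is converted into N-allyloxycarbonylserotonin F1 (allyl chloroformate, NaHCO3, THF/H2O), which is O-alkylated with 9 (K2CO3, MeCN) to the aryloxyacetyl imide F2. F2 is combined with aldehyde 4 (MgCl2, Et3N, TMSCl, EtOAc) to give the (2R,3R)-anti-aldol silyl ether F3. NaBH4 in THF/H2O followed by a dilute HCl work-up removes the auxiliary and the silyl group to give the diol ester F4, and LiOH gives the acid F5. Pd(PPh3)4/morpholine cleaves both allyl groups to the amino acid F6, which is lactamised under high dilution (DPPA, NaHCO3, DMF) to give 14 directly.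

2. Step 6 (acyl transfer from the activated imide to phenoxide or carbonate with loss of the auxiliary, or competing N-alkylation). The fallback attaches the auxiliary last; it sets out from 7 and comes back at 10. Alkylation of 7 with tert-butyl bromoacetate (K2CO3, MeCN) gives the tert-butyl aryloxyacetate F7, and TFA/CH2Cl2 gives the aryloxyacetic acid F8. F8 is converted into its mixed pivalic anhydride (PivCl, Et3N, THF, −20 °C), which acylates 8 in the presence of LiCl to give 10.

3. Step 8 (retro-aldol opening of the macrocycle under the basic hydride conditions, or hydride attack at the ring carbonyl of the oxazolidinone). The fallback blocks the retro-aldol path with a protecting group; it sets out from 12 and comes back at 13. TESCl/imidazole (DMF) gives the C7 triethylsilyl ether F9, LiBH4 (THF, 0 °C) then gives the primary alcohol F10 without an aldolate being formed, and TBAF/AcOH (THF) removes the silyl group to give 13.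

**Further compounds**
F1 | step 7 | allyl N-[2-(5-hydroxy-1H-indol-3-yl)ethyl]carbamate | C=CCOC(=O)NCCc1c[nH]c2ccc(O)cc12
F2 | step 7 | allyl N-[2-(5-{2-[(S)-4-benzyl-2-oxooxazolidin-3-yl]-2-oxoethoxy}-1H-indol-3-yl)ethyl]carbamate | C=CCOC(=O)NCCc1c[nH]c2ccc(OCC(=O)N3[C@@H](Cc4ccccc4)COC3=O)cc12
F3 | step 7 | acyclic (2R,3R)-anti-aldol imide as its O-trimethylsilyl ether (methyl cinnamate and N-Alloc retained) | COC(=O)/C=C/c1ccc(Oc2cc(cc(OC)c2OCC=C)[C@@H](O[Si](C)(C)C)[C@@H](Oc3ccc4[nH]cc(CCNC(=O)OCC=C)c4c3)C(=O)N3[C@@H](Cc4ccccc4)COC3=O)cc1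
F4 | step 7 | acyclic (7R,8S)-diol methyl ester with N-Alloc and O-allyl groups | COC(=O)/C=C/c1ccc(Oc2cc(cc(OC)c2OCC=C)[C@@H](O)[C@@H](Oc3ccc4[nH]cc(CCNC(=O)OCC=C)c4c3)CO)cc1
F5 | step 7 | acyclic (7R,8S)-diol cinnamic acid with N-Alloc and O-allyl groups | OC(=O)/C=C/c1ccc(Oc2cc(cc(OC)c2OCC=C)[C@@H](O)[C@@H](Oc3ccc4[nH]cc(CCNC(=O)OCC=C)c4c3)CO)cc1
F6 | step 7 | acyclic (7R,8S) amino acid with free amine, phenol and diol | OC(=O)/C=C/c1ccc(Oc2cc(cc(OC)c2O)[C@@H](O)[C@@H](Oc3ccc4[nH]cc(CCN)c4c3)CO)cc1
F7 | step 6 | tert-butyl 2-{[3-(2-{(E)-3-[4-(2-(allyloxy)-5-formyl-3-methoxyphenoxy)phenyl]acrylamido}ethyl)-1H-indol-5-yl]oxy}acetate | O=Cc1cc(OC)c(OCC=C)c(Oc2ccc(/C=C/C(=O)NCCc3c[nH]c4ccc(OCC(=O)OC(C)(C)C)cc34)cc2)c1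
F8 | step 6 | 2-{[3-(2-{(E)-3-[4-(2-(allyloxy)-5-formyl-3-methoxyphenoxy)phenyl]acrylamido}ethyl)-1H-indol-5-yl]oxy}acetic acid | O=Cc1cc(OC)c(OCC=C)c(Oc2ccc(/C=C/C(=O)NCCc3c[nH]c4ccc(OCC(=O)O)cc34)cc2)c1
F9 | step 8 | C7 O-triethylsilyl ether of macrocyclic aldol imide 12 | COc1cc2cc(c1OCC=C)Oc1ccc(cc1)/C=C/C(=O)NCCc1c[nH]c3ccc(cc13)O[C@@H](C(=O)N4[C@@H](Cc5ccccc5)COC4=O)[C@@H]2O[Si](CC)(CC)CC
F10 | step 8 | C7 O-triethylsilyl ether of O-allyl macrocyclic diol 13 | COc1cc2cc(c1OCC=C)Oc1ccc(cc1)/C=C/C(=O)NCCc1c[nH]c3ccc(cc13)O[C@@H](CO)[C@@H]2O[Si](CC)(CC)CC
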